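**Plan**
1. Retrosynthetic cuts: (i) C2–C3 and C4–C4a of the upper flavan unit together, which removes its whole ring C; (ii) the C4–C8 bond between middle and lower unit; (iii) O1–C2 and the α,β-bond of a chalcone for ring C of the middle unit.
2. Enabling feature: ring C of the upper unit is an aryl ether (C2–O1–C8a=C4a), and its C4 is benzylic to C8 of the middle ring A, a carbon flanked by O1 and O7. An aryl oxocarbenium ion C2=O1(+)–C8a=C4a (four atoms) and a C8-bound (E)-enol acetate C3=C4 (two atoms; C3 nucleophilic, C4 cation-stabilised) can therefore close the ring in one cationic [4+2] event.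
3. Forward order: middle ring A (2-bromoresorcinol, Br marks the future C8) → chalcone → epoxide → middle ring C → 3,4-diol → C4–C8 coupling with benzylated (−)-epicatechin → C3 inversion → Br exchanged for the (E)-enol acetate → upper rings A, C and B added last → deprotection.
4. Stereochemistry: lower unit bought as (−)-epicatechin; middle C2/C3 from Juliá–Colonna epoxidation, C4 by trans attack on the C4 cation, C3 then inverted (oxidation, bulky hydride) to all-cis; upper C2, C3 and C4 all set in the key step (chiral counter-anion, endo approach, (E)-alkene geometry with acetate participation).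
5. Helpers: enol acetate (directs regiochemistry, participates, becomes the 3-OH), pivalate leaving group, benzyl ethers; all are removed in the last two steps.

Key step: step 16

Remark: the chiral acid of step 16 is written as its (R) enantiomer and is assumed to be the one matched to the (2R,3R,4R) sense; if induction proves opposite, its antipode is used.

**Route**

Step 1
Reactants: 1 2-bromoresorcinol
Product: 2 1-(3-bromo-2,4-dihydroxyphenyl)ethanone
Conditions: AcOH, BF3·OEt2, 90 °C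
Reagents that add atoms: acetic acid, CC(O)=O
Why: Friedel–Crafts (Nencki-type) acylation with loss of water; the two free positions ortho/para to the hydroxyls are equivalent, so one ketone should form with bromine between the two oxygens (the future C8 of the middle unit).

Step 2
Reactants: 2 1-(3-bromo-2,4-dihydroxyphenyl)ethanone
Product: 3 1-[4-(benzyloxy)-3-bromo-2-hydroxyphenyl]ethanone
Conditions: BnBr (1.05 equiv), K2CO3, acetone, reflux
Reagents that add atoms: benzyl bromide, BrCc1ccccc1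
Why: Williamson etherification; the 2-OH is chelated to the acetyl carbonyl, so the 4-OH should be benzylated selectively.

Step 3
Reactants: 3 1-[4-(benzyloxy)-3-bromo-2-hydroxyphenyl]ethanone
Product: 4 1-[4-(benzyloxy)-3-bromo-2-(methoxymethoxy)phenyl]ethanone
Conditions: NaH, DMF, 0 °C; MOMCl
Reagents that add atoms: chloromethyl methyl ether, COCCl
Why: O-alkylation of the sodium phenoxide masks the chelated phenol so that the chalcone of step 4 cannot cyclise under base.

Step 4
Reactants: 4 1-[4-(benzyloxy)-3-bromo-2-(methoxymethoxy)phenyl]ethanone; 5 3,4,5-tris(benzyloxy)benzaldehyde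
Product: 6 (E)-1-[4-(benzyloxy)-3-bromo-2-(methoxymethoxy)phenyl]-3-[3,4,5-tris(benzyloxy)phenyl]prop-2-en-1-one
Conditions: KOH, EtOH/THF, rt
Reagents that add atoms: none
Why: Claisen–Schmidt (crossed aldol) condensation; dehydration of the aldol should give the (E)-chalcone.

Step 5
Reactants: 6 (E)-chalcone
Product: 7 [(2R,3S)-3-[3,4,5-tris(benzyloxy)phenyl]oxiran-2-yl][4-(benzyloxy)-3-bromo-2-(methoxymethoxy)phenyl]methanone
Conditions: poly-L-leucine, urea–H2O2, 1,8-diazabicyclo[5.4.0]undec-7-ene (DBU), THF, rt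
Reagents that add atoms: urea–hydrogen peroxide, NC(N)=O.OO
Why: Juliá–Colonna epoxidation (conjugate addition of hydroperoxide inside the polypeptide helix); poly-L-leucine should deliver the (2R,3S)-epoxy ketone, the catalyst-set centres of the middle unit.

Step 6
Reactants: 7 (2R,3S)-epoxy ketone
Product: 9 (2R,3R)-7-(benzyloxy)-8-bromo-3-hydroxy-2-[3,4,5-tris(benzyloxy)phenyl]chroman-4-one, via free phenol epoxy ketone 8 (not isolated)
Conditions: HCl, MeOH/THF, 50 °C
Reagents that add atoms: none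
Why: Acid removes the MOM group and the freed phenol opens the epoxide at the benzylic carbon (6-endo, activated by the 4-benzyloxyaryl group) with inversion while the α-carbon keeps its configuration, which should give the 2,3-trans (2R,3R)-dihydroflavonol.

Step 7
Reactants: 9 (2R,3R)-dihydroflavonol
Product: 10 (2R,3S,4R)-7-(benzyloxy)-8-bromo-2-[3,4,5-tris(benzyloxy)phenyl]chromane-3,4-diol
Conditions: NaBH4, MeOH/THF, 0 °C
Reagents that add atoms: none
Why: Borohydride reduction of the aryl ketone should give mainly the 2,3-trans-3,4-trans diol; the C4 configuration is immaterial because C4 is ionised in step 9.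

Step 8
Reactants: 11 (−)-epicatechin
Product: 12 3,5,7,3',4'-penta-O-benzyl-(−)-epicatechin
Conditions: NaH, BnBr, DMF, 0 °C → rt
Reagents that add atoms: benzyl bromide, BrCc1ccccc1
Why: Williamson etherification of all five hydroxyls; the 3-O-benzyl group keeps the lower unit inert in steps 10 to 12 and the two stereocentres are bought.

Step 9
Reactants: 10 (2R,3S,4R)-flavan-3,4-diol; 12 penta-O-benzyl-(−)-epicatechin
Product: 13 8-bromo-7,3',4',5'-tetra-O-benzylrobinetinidol-(4α→8)-3,5,7,3',4'-penta-O-benzylepicatechin [upper unit (2R,3S,4S), lower unit (2R,3R)]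
Conditions: 12 (3 equiv), BF3·OEt2 (0.3 equiv), DCM, −30 → 0 °C
Reagents that add atoms: none
Why: Lewis-acid ionisation of the benzylic 4-OH, which leaves as water, gives a C4 cation stabilised by O1 and the para 7-benzyloxy group, which undergoes Friedel–Crafts attack by C8 of 12 (the usual site of benzylated flavan-3-ols) on the face anti to the 3-OH, setting 4S (3,4-trans); the bromine and the 5-deoxy ring A keep the electrophile from adding to itself.

Step 10
Reactants: 13 4α→8 dimer with free upper 3-OH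
Product: 14 upper-unit 3-ketone of 13 [upper unit (2R,4S)-3-oxo, lower unit (2R,3R)]
Conditions: Dess–Martin periodinane, pyridine, DCM, rt
Reagents that add atoms: none
Why: Dess–Martin oxidation of the only free hydroxyl under buffered neutral conditions should give the flavan-3-one without touching C2 or C4, whose equatorial cis-diaryl arrangement is also the thermodynamic one.

Step 11
Reactants: 14 upper-unit 3-ketone
Product: 15 8-bromo-7,3',4',5'-tetra-O-benzylepirobinetinidol-(4α→8)-penta-O-benzylepicatechin [upper unit (2R,3R,4S) all-cis, lower unit (2R,3R)]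
Conditions: LiBH(s-Bu)3 (L-Selectride), THF, −78 °C; H2O
Reagents that add atoms: none
Why: The bulky hydride should attack the ketone from the β face, opposite the two α-oriented equatorial aryl groups at C2 and C4, giving the axial all-cis 3R alcohol, as in the catechin-to-epicatechin inversion.

Step 12
Reactants: 15 all-cis dimer alcohol
Product: 16 3-O-acetate of 15
Conditions: Ac2O, pyridine, 4-(dimethylamino)pyridine (DMAP), rt
Reagents that add atoms: acetic anhydride, CC(=O)OC(C)=O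
Why: DMAP-catalysed acylation; the acetate keeps this hydroxyl from trapping the oxocarbenium ion of step 16.

Step 13
Reactants: 16 dimer bromide acetate; 17 vinylboronic acid pinacol ester
Product: 19 potassium (E)-alkenyltrifluoroborate (the C8 bromine of 16 replaced by (E)-CH=CH–BF3K), via (E)-alkenyl pinacol boronate 18 (not isolated)
Conditions: 17 (3 equiv), Pd[P(t-Bu)3]2 (5 mol %), Cy2NMe, dioxane, 80 °C; then KHF2, MeOH/H2O, rt
Reagents that add atoms: potassium hydrogen difluoride, [K+].[F-].F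
Why: Heck reaction (insertion at the unsubstituted alkene carbon, syn β-hydride elimination) should give the (E)-alkenyl boronate, which KHF2 converts in the same flask to the trifluoroborate.

Step 14
Reactants: 19 potassium (E)-alkenyltrifluoroborate
Product: 20 (E)-enol acetate (C8 of the upper unit of the dimer bears (E)-CH=CH–OAc)
Conditions: AcOH (3 equiv), CuBr (10 mol %), DMAP (20 mol %), 4 Å MS, O2 (1 atm), MeCN/DCE, 40 °C
Reagents that add atoms: acetic acid, CC(O)=O
Why: Chan–Lam-type oxidative C–O coupling of an alkenyltrifluoroborate with a carboxylic acid, which should proceed with retention of the (E) geometry.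

Step 15
Reactants: 5 3,4,5-tris(benzyloxy)benzaldehyde; 21 3-(benzyloxy)phenol
Product: 23 [3-(benzyloxy)phenoxy][3,4,5-tris(benzyloxy)phenyl]methyl pivalate (racemic), via α-chloroalkyl pivalate 22 (not isolated)
Conditions: PivCl (1.0 equiv), ZnCl2 (2 mol %), DCM, 0 °C; then 21, i-Pr2NEt, −20 °C → rt
Reagents that add atoms: pivaloyl chloride, CC(C)(C)C(Cl)=O
Why: ZnCl2-catalysed addition of the acyl chloride to the aldehyde gives the α-chloroalkyl ester, whose benzylic chloride is displaced by the phenol (acyloxyalkyl ether formation); the acetal centre is erased on ionisation, so no control is needed.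

Step 16
Reactants: 20 (E)-enol acetate; 23 acyloxy acetal
Product: 25 fully protected trimer [upper unit (2R,3R,4R) with 3-OAc; middle unit (2R,3R,4S) with 3-OAc; lower unit (2R,3R); thirteen benzyl ethers], via aryl oxocarbenium ion 24 (not isolated)
Conditions: (R)-3,3'-bis(2,4,6-triisopropylphenyl)-1,1'-binaphthyl-2,2'-diyl N-(trifluoromethylsulfonyl)phosphoramide (10 mol %), 4 Å MS, toluene, −40 → −20 °C; 23 (1.5 equiv) added slowly
Reagents that add atoms: none
Why: Proposed new method: the chiral acid ionises 23 (loss of pivalic acid) to the aryl oxocarbenium ion 24, a cationic 2-oxadiene (C2=O1(+)–C8a=C4a) paired with the chiral phosphoramide anion, and the enol acetate adds to C2 through its oxygen-bearing carbon (future C3) because the developing cation at C4 is stabilised by the 2,6-dioxygenated ring A of the middle unit whereas the ester oxygen is a poor donor; the closest known reactions are the SnCl4-mediated oxa-Povarov reaction of aryl oxocarbenium ions with styrenes and the chiral-acid-catalysed Povarov reaction of enecarbamates. Ring C of the upper unit closes as the second bond of this formal inverse-demand [4+2] annulation, in stepwise terms a six-membered Friedel–Crafts alkylation of C4a by the C4 cation in which the arene bond C4a=C8a becomes endocyclic (6-endo). C2 is set by the chiral counter-anion, which shields one face of the (E)-oxocarbenium ion (catalyst control, since the existing centres of 20 are remote). C3 follows from an endo (synclinal) approach in which the ester carbonyl lies over the cationic O1–C2 unit, giving the 2,3-cis relation. C4 follows from the (E)-alkene geometry if the event is concerted and, if the cation is free, from allylic 1,3-strain with the ortho oxygens plus anchimeric assistance of the 3-acetoxy group (trans-dioxolanylium opened with inversion), both of which lead to 3,4-trans. The step needs alkene-over-arene attack (C6–H of the lower unit is flanked by two benzyloxy groups and 23 is kept dilute by slow addition), six-membered closure at C4a (ortho to O1, para to the 7-benzyloxy group) in preference to five-membered closure onto ring B or closure between the two oxygens, and 4→8 regiochemistry, which is fixed because C4 is already bonded to C8 of the middle unit.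

Step 17
Reactants: 25 fully protected trimer
Product: 26 trimer 3,3-diol (upper and middle 3-OH free, thirteen benzyl ethers)
Conditions: K2CO3, MeOH/THF, rt
Reagents that add atoms: none
Why: Zemplén-type transesterification should remove both acetates without touching benzyl ethers or stereocentres.

Step 18
Reactants: 26 trimer 3,3-diol
Product: 27 CNP0115797.2, epirobinetinidol-(4β→8)-epirobinetinidol-(4α→8)-epicatechin
Conditions: H2 (1 atm), Pd(OH)2/C, THF/MeOH/H2O, rt
Reagents that add atoms: none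
Why: Hydrogenolysis should cleave all thirteen benzyl ethers under neutral conditions that leave the 5-deoxy interflavan bonds and all eight stereocentres intact.

**Compound list**
1 | 2-bromoresorcinol | Oc1cccc(O)c1Br | starting material
2 | 1-(3-bromo-2,4-dihydroxyphenyl)ethanone | CC(=O)c1ccc(O)c(Br)c1O | intermediate
3 | 1-[4-(benzyloxy)-3-bromo-2-hydroxyphenyl]ethanone | CC(=O)c1ccc(OCc2ccccc2)c(Br)c1O | intermediate
4 | 1-[4-(benzyloxy)-3-bromo-2-(methoxymethoxy)phenyl]ethanone | CC(=O)c1ccc(OCc2ccccc2)c(Br)c1OCOC | intermediate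
5 | 3,4,5-tris(benzyloxy)benzaldehyde | O=Cc1cc(OCc2ccccc2)c(OCc2ccccc2)c(OCc2ccccc2)c1 | starting material
6 | (E)-1-[4-(benzyloxy)-3-bromo-2-(methoxymethoxy)phenyl]-3-[3,4,5-tris(benzyloxy)phenyl]prop-2-en-1-one | COCOc1c(Br)c(OCc2ccccc2)ccc1C(=O)/C=C/c1cc(OCc2ccccc2)c(OCc2ccccc2)c(OCc2ccccc2)c1 | intermediate
7 | [(2R,3S)-3-[3,4,5-tris(benzyloxy)phenyl]oxiran-2-yl][4-(benzyloxy)-3-bromo-2-(methoxymethoxy)phenyl]methanone | COCOc1c(Br)c(OCc2ccccc2)ccc1C(=O)[C@@H]1O[C@H]1c1cc(OCc2ccccc2)c(OCc2ccccc2)c(OCc2ccccc2)c1 | intermediate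
8 | [(2R,3S)-3-[3,4,5-tris(benzyloxy)phenyl]oxiran-2-yl][4-(benzyloxy)-3-bromo-2-hydroxyphenyl]methanone | Oc1c(Br)c(OCc2ccccc2)ccc1C(=O)[C@@H]1O[C@H]1c1cc(OCc2ccccc2)c(OCc2ccccc2)c(OCc2ccccc2)c1 | intermediate
9 | (2R,3R)-7-(benzyloxy)-8-bromo-3-hydroxy-2-[3,4,5-tris(benzyloxy)phenyl]chroman-4-one | O=C1[C@H](O)[C@@H](c2cc(OCc3ccccc3)c(OCc3ccccc3)c(OCc3ccccc3)c2)Oc2c(Br)c(OCc3ccccc3)ccc12 | intermediate
10 | (2R,3S,4R)-7-(benzyloxy)-8-bromo-2-[3,4,5-tris(benzyloxy)phenyl]chromane-3,4-diol | O[C@H]1[C@H](O)[C@@H](c2cc(OCc3ccccc3)c(OCc3ccccc3)c(OCc3ccccc3)c2)Oc2c(Br)c(OCc3ccccc3)ccc12 | intermediate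
11 | (−)-epicatechin, (2R,3R) | Oc1cc(O)c2c(c1)O[C@H](c1ccc(O)c(O)c1)[C@H](O)C2 | starting material
12 | 3,5,7,3',4'-penta-O-benzyl-(−)-epicatechin | c1ccccc1COc1cc(OCc3ccccc3)c2c(c1)O[C@H](c1ccc(OCc3ccccc3)c(OCc3ccccc3)c1)[C@H](OCc3ccccc3)C2 | intermediate
13 | 8-bromo-7,3',4',5'-tetra-O-benzylrobinetinidol-(4α→8)-penta-O-benzylepicatechin; upper (2R,3S,4S), lower (2R,3R) | Brc1c(OCc3ccccc3)ccc2c1O[C@H](c1cc(OCc3ccccc3)c(OCc3ccccc3)c(OCc3ccccc3)c1)[C@@H](O)[C@@H]2c1c(OCc3ccccc3)cc(OCc3ccccc3)c2c1O[C@H](c1ccc(OCc3ccccc3)c(OCc3ccccc3)c1)[C@H](OCc3ccccc3)C2 | intermediate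
14 | upper-unit 3-ketone of 13; upper (2R,4S), lower (2R,3R) | Brc1c(OCc3ccccc3)ccc2c1O[C@H](c1cc(OCc3ccccc3)c(OCc3ccccc3)c(OCc3ccccc3)c1)C(=O)[C@@H]2c1c(OCc3ccccc3)cc(OCc3ccccc3)c2c1O[C@H](c1ccc(OCc3ccccc3)c(OCc3ccccc3)c1)[C@H](OCc3ccccc3)C2 | intermediate
15 | 8-bromo-7,3',4',5'-tetra-O-benzylepirobinetinidol-(4α→8)-penta-O-benzylepicatechin; upper (2R,3R,4S) all-cis, lower (2R,3R) | Brc1c(OCc3ccccc3)ccc2c1O[C@H](c1cc(OCc3ccccc3)c(OCc3ccccc3)c(OCc3ccccc3)c1)[C@H](O)[C@@H]2c1c(OCc3ccccc3)cc(OCc3ccccc3)c2c1O[C@H](c1ccc(OCc3ccccc3)c(OCc3ccccc3)c1)[C@H](OCc3ccccc3)C2 | intermediate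
16 | upper-unit 3-O-acetate of 15 | Brc1c(OCc3ccccc3)ccc2c1O[C@H](c1cc(OCc3ccccc3)c(OCc3ccccc3)c(OCc3ccccc3)c1)[C@H](OC(C)=O)[C@@H]2c1c(OCc3ccccc3)cc(OCc3ccccc3)c2c1O[C@H](c1ccc(OCc3ccccc3)c(OCc3ccccc3)c1)[C@H](OCc3ccccc3)C2 | intermediate
17 | vinylboronic acid pinacol ester | C=CB1OC(C)(C)C(C)(C)O1 | starting material
18 | (E)-alkenyl pinacol boronate: 16 with Br replaced by (E)-CH=CH–B(pinacolato) | CC1(C)OB(OC1(C)C)/C=C/c1c(OCc3ccccc3)ccc2c1O[C@H](c1cc(OCc3ccccc3)c(OCc3ccccc3)c(OCc3ccccc3)c1)[C@H](OC(C)=O)[C@@H]2c1c(OCc3ccccc3)cc(OCc3ccccc3)c2c1O[C@H](c1ccc(OCc3ccccc3)c(OCc3ccccc3)c1)[C@H](OCc3ccccc3)C2 | intermediate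
19 | potassium (E)-alkenyltrifluoroborate: 16 with Br replaced by (E)-CH=CH–BF3K | [K+].F[B-](F)(F)/C=C/c1c(OCc3ccccc3)ccc2c1O[C@H](c1cc(OCc3ccccc3)c(OCc3ccccc3)c(OCc3ccccc3)c1)[C@H](OC(C)=O)[C@@H]2c1c(OCc3ccccc3)cc(OCc3ccccc3)c2c1O[C@H](c1ccc(OCc3ccccc3)c(OCc3ccccc3)c1)[C@H](OCc3ccccc3)C2 | intermediate
20 | (E)-enol acetate: 16 with Br replaced by (E)-CH=CH–OAc | CC(=O)O/C=C/c1c(OCc3ccccc3)ccc2c1O[C@H](c1cc(OCc3ccccc3)c(OCc3ccccc3)c(OCc3ccccc3)c1)[C@H](OC(C)=O)[C@@H]2c1c(OCc3ccccc3)cc(OCc3ccccc3)c2c1O[C@H](c1ccc(OCc3ccccc3)c(OCc3ccccc3)c1)[C@H](OCc3ccccc3)C2 | intermediate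
21 | 3-(benzyloxy)phenol | Oc1cccc(OCc2ccccc2)c1 | starting material
22 | chloro[3,4,5-tris(benzyloxy)phenyl]methyl pivalate (racemic) | CC(C)(C)C(=O)OC(Cl)c1cc(OCc2ccccc2)c(OCc2ccccc2)c(OCc2ccccc2)c1 | intermediate
23 | [3-(benzyloxy)phenoxy][3,4,5-tris(benzyloxy)phenyl]methyl pivalate (racemic) | CC(C)(C)C(=O)OC(Oc1cccc(OCc2ccccc2)c1)c1cc(OCc2ccccc2)c(OCc2ccccc2)c(OCc2ccccc2)c1 | intermediate
24 | [3-(benzyloxy)phenyl][3,4,5-tris(benzyloxy)benzylidene]oxonium ion (cation of the ion pair with the catalyst anion) | C(=[O+]c1cccc(OCc2ccccc2)c1)c1cc(OCc2ccccc2)c(OCc2ccccc2)c(OCc2ccccc2)c1 | intermediate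
25 | fully protected trimer: upper (2R,3R,4R) 3-OAc, middle (2R,3R,4S) 3-OAc, lower (2R,3R); thirteen O-benzyl groups | c3ccccc3COc1ccc2c(c1)O[C@H](c1cc(OCc3ccccc3)c(OCc3ccccc3)c(OCc3ccccc3)c1)[C@H](OC(C)=O)[C@H]2c1c(OCc3ccccc3)ccc2c1O[C@H](c1cc(OCc3ccccc3)c(OCc3ccccc3)c(OCc3ccccc3)c1)[C@H](OC(C)=O)[C@@H]2c1c(OCc3ccccc3)cc(OCc3ccccc3)c2c1O[C@H](c1ccc(OCc3ccccc3)c(OCc3ccccc3)c1)[C@H](OCc3ccccc3)C2 | intermediate
26 | trideca-O-benzyl trimer with free upper and middle 3-OH | c3ccccc3COc1ccc2c(c1)O[C@H](c1cc(OCc3ccccc3)c(OCc3ccccc3)c(OCc3ccccc3)c1)[C@H](O)[C@H]2c1c(OCc3ccccc3)ccc2c1O[C@H](c1cc(OCc3ccccc3)c(OCc3ccccc3)c(OCc3ccccc3)c1)[C@H](O)[C@@H]2c1c(OCc3ccccc3)cc(OCc3ccccc3)c2c1O[C@H](c1ccc(OCc3ccccc3)c(OCc3ccccc3)c1)[C@H](OCc3ccccc3)C2 | intermediate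
27 | CNP0115797.2, epirobinetinidol-(4β→8)-epirobinetinidol-(4α→8)-epicatechin | Oc1ccc2c(c1)O[C@H](c1cc(O)c(O)c(O)c1)[C@H](O)[C@H]2c1c(O)ccc2c1O[C@H](c1cc(O)c(O)c(O)c1)[C@H](O)[C@@H]2c1c(O)cc(O)c2c1O[C@H](c1ccc(O)c(O)c1)[C@H](O)C2 | target

**Step count and risks**
Total steps: 18. Longest linear sequence: 16 steps (1–7, 9–14, 16–18).

Steps most likely to fail:

1. Step 16 (Proposed new method). What may go wrong: poor facial or endo/exo selectivity, attack of the alkene through the wrong carbon, or capture of the C4 cation by ring B in a five-membered closure. Fallback with known reactions, setting out from 19 and coming back at 26: a 1,2-addition of 19 to aldehyde 5, catalysed by Rh(acac)(CO)2 with 1,1'-bis(diphenylphosphino)ferrocene (DME/H2O, 80 °C), gives the (E)-allylic alcohol F1 as both carbinol epimers. Sharpless kinetic-resolution epoxidation (Ti(Oi-Pr)4, L-(+)-diisopropyl tartrate, t-BuOOH, 4 Å MS, DCM, −20 °C) should epoxidise only the (R)-carbinol epimer, anti to the hydroxyl, to the anti epoxy alcohol F2. Mitsunobu etherification with 21 (PPh3, DIAD, toluene, 0 °C) inverts the carbinol and gives the aryl ether epoxide F3. A Lewis-acid epoxy-arene cyclisation (BF3·OEt2 cat., DCM, −78 °C; 6-endo, arene attack at the benzylic epoxide carbon with inversion) closes ring C as the 2,3-cis-3,4-trans alcohol F4. K2CO3 in MeOH then removes the remaining acetate and gives 26. Every centre here comes from a stereospecific step (tartrate-controlled epoxidation, inversion at C2, inversion at C4).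

2. Step 14. What may go wrong: protodeboronation or oxidative homocoupling of the electron-rich styryl trifluoroborate instead of C–O coupling (the hindered Heck reaction of step 13 feeds the same weak point). Fallback setting out from 16 and coming back at 20: Suzuki–Miyaura coupling of 16 with commercial (E)-2-ethoxyvinylboronic acid pinacol ester (Pd(OAc)2, 2-dicyclohexylphosphino-2',6'-dimethoxybiphenyl, K3PO4, toluene, 80 °C) gives the (E)-enol ethyl ether F5. Mild hydrolysis (aq. HCl, THF, rt) gives the arylacetaldehyde F6. O-acetylation of its enol (Ac2O, Et3N, DMAP cat., DCM) should give 20 as an E/Z mixture in which E is expected to prevail; it is enriched by iodine-catalysed equilibration and chromatography.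

3. Step 9. What may go wrong: low facial selectivity at C4 (4α versus 4β) or competing attack through C6 of the nucleophile. Fallback setting out from 10 and coming back at 13: acetylation (Ac2O, pyridine, DMAP) gives the 3,4-di-O-acetate F7. Me3SiOTf-catalysed coupling with 12 (DCM, −40 °C) then runs under anchimeric control: the 3-O-acetyl group bridges the C4 cation on the β face, so C8 of 12 must enter from the α face, giving the 3-O-acetyl dimer F8. K2CO3 in MeOH returns 13.

**Further compounds**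
F1 | step 16 | (E)-allylic alcohol, both carbinol epimers: C8 of the upper unit of the dimer acetate bears (E)-CH=CH–CH(OH)–[3,4,5-tris(benzyloxy)phenyl] | OC(c1cc(OCc3ccccc3)c(OCc3ccccc3)c(OCc3ccccc3)c1)/C=C/c1c(OCc3ccccc3)ccc2c1O[C@H](c1cc(OCc3ccccc3)c(OCc3ccccc3)c(OCc3ccccc3)c1)[C@H](OC(C)=O)[C@@H]2c1c(OCc3ccccc3)cc(OCc3ccccc3)c2c1O[C@H](c1ccc(OCc3ccccc3)c(OCc3ccccc3)c1)[C@H](OCc3ccccc3)C2
F2 | step 16 | anti epoxy alcohol: trans-(2S,3S)-oxirane with (S)-carbinol | O[C@@H](c1cc(OCc3ccccc3)c(OCc3ccccc3)c(OCc3ccccc3)c1)[C@@H]1O[C@H]1c1c(OCc3ccccc3)ccc2c1O[C@H](c1cc(OCc3ccccc3)c(OCc3ccccc3)c(OCc3ccccc3)c1)[C@H](OC(C)=O)[C@@H]2c1c(OCc3ccccc3)cc(OCc3ccccc3)c2c1O[C@H](c1ccc(OCc3ccccc3)c(OCc3ccccc3)c1)[C@H](OCc3ccccc3)C2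
F3 | step 16 | 3-(benzyloxy)phenyl ether of F2 with inverted ether carbon (syn to the epoxide oxygen) | O(c1cccc(OCc3ccccc3)c1)[C@H](c1cc(OCc3ccccc3)c(OCc3ccccc3)c(OCc3ccccc3)c1)[C@@H]1O[C@H]1c1c(OCc3ccccc3)ccc2c1O[C@H](c1cc(OCc3ccccc3)c(OCc3ccccc3)c(OCc3ccccc3)c1)[C@H](OC(C)=O)[C@@H]2c1c(OCc3ccccc3)cc(OCc3ccccc3)c2c1O[C@H](c1ccc(OCc3ccccc3)c(OCc3ccccc3)c1)[C@H](OCc3ccccc3)C2
F4 | step 16 | protected trimer with free upper 3-OH and middle 3-OAc; upper (2R,3R,4R), middle (2R,3R,4S), lower (2R,3R) | c3ccccc3COc1ccc2c(c1)O[C@H](c1cc(OCc3ccccc3)c(OCc3ccccc3)c(OCc3ccccc3)c1)[C@H](O)[C@H]2c1c(OCc3ccccc3)ccc2c1O[C@H](c1cc(OCc3ccccc3)c(OCc3ccccc3)c(OCc3ccccc3)c1)[C@H](OC(C)=O)[C@@H]2c1c(OCc3ccccc3)cc(OCc3ccccc3)c2c1O[C@H](c1ccc(OCc3ccccc3)c(OCc3ccccc3)c1)[C@H](OCc3ccccc3)C2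
F5 | step 14 | (E)-enol ethyl ether: 16 with Br replaced by (E)-CH=CH–OEt | CCO/C=C/c1c(OCc3ccccc3)ccc2c1O[C@H](c1cc(OCc3ccccc3)c(OCc3ccccc3)c(OCc3ccccc3)c1)[C@H](OC(C)=O)[C@@H]2c1c(OCc3ccccc3)cc(OCc3ccccc3)c2c1O[C@H](c1ccc(OCc3ccccc3)c(OCc3ccccc3)c1)[C@H](OCc3ccccc3)C2
F6 | step 14 | arylacetaldehyde: 16 with Br replaced by CH2CHO | O=CCc1c(OCc3ccccc3)ccc2c1O[C@H](c1cc(OCc3ccccc3)c(OCc3ccccc3)c(OCc3ccccc3)c1)[C@H](OC(C)=O)[C@@H]2c1c(OCc3ccccc3)cc(OCc3ccccc3)c2c1O[C@H](c1ccc(OCc3ccccc3)c(OCc3ccccc3)c1)[C@H](OCc3ccccc3)C2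
F7 | step 9 | (2R,3R,4R)-7-(benzyloxy)-8-bromo-2-[3,4,5-tris(benzyloxy)phenyl]chromane-3,4-diyl diacetate | CC(=O)O[C@H]1[C@H](OC(C)=O)[C@@H](c2cc(OCc3ccccc3)c(OCc3ccccc3)c(OCc3ccccc3)c2)Oc2c(Br)c(OCc3ccccc3)ccc12
F8 | step 9 | upper-unit 3-O-acetate of 13; upper (2R,3S,4S), lower (2R,3R) | Brc1c(OCc3ccccc3)ccc2c1O[C@H](c1cc(OCc3ccccc3)c(OCc3ccccc3)c(OCc3ccccc3)c1)[C@@H](OC(C)=O)[C@@H]2c1c(OCc3ccccc3)cc(OCc3ccccc3)c2c1O[C@H](c1ccc(OCc3ccccc3)c(OCc3ccccc3)c1)[C@H](OCc3ccccc3)C2
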